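The top flavan unit is built on the intact middle–bottom dimer instead of being coupled as a flavan. Its ring C is cut at C3–C4 and O1–C2: C3 carries oxygen and C4 carries both ring A of the top unit and C8 of the middle unit, so C4 is a diarylmethyl electrophile (an ortho-quinone methide) and C3 the α-carbon of an alkoxyacetaldehyde. One amine-catalysed step joins C3 to C4, sets both stereocentres and closes the lactol. Its precursor is the galloylated dimer bearing at C8 of the middle unit a hydroxymethine that carries a 2-hydroxy-4,6-bis(benzyloxy)phenyl ring, with all other hydroxyls as benzyl ethers.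

Key step: step 9

Remarks on the chemistry
- Abbreviations: Bn = benzyl; flavan numbering, primes for ring B; "upper unit" is the unit that becomes the middle unit of the target, "lower unit" the bottom unit.
- Structure check: the target reads as epigallocatechin-(4β→8)-epigallocatechin 3-O-gallate-(4β→8)-epigallocatechin. Every unit is 2R,3R (2,3-cis) and each interflavan bond is trans to the neighbouring C3 oxygen. The structures of 13 and 18 carry these configurations and needed no correction.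
- Consequence for the top unit: step 9 must give 3R and 3,4-trans (4β). The 2,3-cis relation then requires the anti (2S,3R) alcohol and ring closure with inversion.
- Precursor design: 13 has exactly one free phenol, so only one quinone methide can form. It is used as the carbinol epimer mixture and is not chromatographed on silica. The C8 carbon is introduced by bromine–lithium exchange before the ester is present; the ester goes on afterwards.
- Assumption: 3,4,5-tris(benzyloxy)benzoic acid (9), 3,5-bis(benzyloxy)phenol (11) and benzyloxyacetaldehyde (14) are taken as commercial.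

Step 1
Reactants: 1 (−)-epigallocatechin
Product: 2 penta-O-benzyl-epigallocatechin
Conditions: BnBr, K2CO3, DMF, 0 °C to rt
Reagents that add atoms: benzyl bromide, BrCc1ccccc1
Why: Williamson etherification under a weak base alkylates the five phenols and leaves the secondary 3-OH untouched, the standard entry to O-benzylated flavan-3-ols; no stereocentre is affected.

Step 2
Reactants: 2 penta-O-benzyl-epigallocatechin
Product: 3 8-bromo-penta-O-benzyl-epigallocatechin
Conditions: NBS, CH2Cl2, −78 °C to rt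
Reagents that add atoms: N-bromosuccinimide, O=C1CCC(=O)N1Br
Why: Electrophilic aromatic bromination of the phloroglucinol-type ring A, which in O-benzylated flavan-3-ols occurs at C8 in preference to C6; the bromine later caps C8 during the flavan coupling and is the handle for lithiation.

Step 3
Reactants: 3 8-bromo-penta-O-benzyl-epigallocatechin
Product: 4 8-bromo-4β-(2-ethoxyethoxy)-penta-O-benzyl-epigallocatechin
Conditions: DDQ, 2-ethoxyethanol, CH2Cl2, rt
Reagents that add atoms: 2-ethoxyethanol, CCOCCO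
Why: DDQ benzylic oxidation at C4 in the presence of an alcohol gives the C4 ether, the alcohol adding anti to the axial 3-OH so that the new C4 centre is 4β (3,4-trans), as established for 2,3-cis flavan-3-ols.

Step 4
Reactants: 2 penta-O-benzyl-epigallocatechin
Product: 5 hexa-O-benzyl-epigallocatechin
Conditions: NaH, BnBr, DMF, 0 °C to rt
Reagents that add atoms: benzyl bromide, BrCc1ccccc1
Why: Williamson etherification of the sodium alkoxide protects the lower-unit 3-OH so that later steps meet one alcohol at a time; no stereocentre is affected.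

Step 5
Reactants: 4 8-bromo-4β-(2-ethoxyethoxy)-penta-O-benzyl-epigallocatechin; 5 hexa-O-benzyl-epigallocatechin (1.5 equiv)
Product: 6 8-bromo dimer alcohol
Conditions: Me3SiOTf (cat.), CH2Cl2, −78 °C; aq. NaHCO3
Reagents that add atoms: none
Why: Lewis-acid-promoted flavan coupling (Friedel–Crafts alkylation after ionisation of the C4 ether): C8 of 5, the most nucleophilic position of its ring A, attacks C4 anti to the axial C3 oxygen, setting the 4β (3,4-trans) interflavan centre as is general for 2,3-cis electrophiles, while the C8 bromine prevents self-condensation of 4.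

Step 6
Reactants: 6 8-bromo dimer alcohol
Product: 8 8-formyl dimer alcohol, via dilithio species 7 (not isolated)
Conditions: n-BuLi (2.2 equiv), THF, −78 °C; DMF, −78 °C to 0 °C; H2O
Reagents that add atoms: N,N-dimethylformamide, CN(C)C=O
Why: Deprotonation of the 3-OH followed by bromine–lithium exchange gives an aryllithium stabilised by two ortho oxygen substituents, which is formylated by DMF (Bouveault formylation); the sequence is placed before esterification so that no carbonyl group competes.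

Step 7
Reactants: 8 8-formyl dimer alcohol; 9 3,4,5-tris(benzyloxy)benzoic acid
Product: 10 8-formyl dimer gallate
Conditions: DCC, DMAP, CH2Cl2, rt
Reagents that add atoms: none
Why: Steglich esterification of the only free hydroxyl, the usual way to galloylate O-benzylated proanthocyanidin dimers; the aryl aldehyde is inert to carbodiimide and DMAP.

Step 8
Reactants: 10 8-formyl dimer gallate; 11 3,5-bis(benzyloxy)phenol
Product: 13 ortho-hydroxy diarylmethanol on the dimer gallate, via bromomagnesium phenoxide 12 (not isolated)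
Conditions: 11, EtMgBr (1 equiv), Et2O, 0 °C; solvent exchange; 10, CH2Cl2, rt; pH 7 buffer, no silica chromatography
Reagents that add atoms: none
Why: ortho-Selective hydroxyalkylation of a magnesium phenoxide by an aldehyde (a chelation-directed Friedel–Crafts-type addition through a six-membered magnesium-bound transition state) attaches the carbon ortho to the phenoxide oxygen and leaves the other phenol carbons untouched; the carbinol centre forms as an epimer mixture, which is of no consequence because it becomes trigonal in step 9.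

Step 9
Reactants: 13 ortho-hydroxy diarylmethanol on the dimer gallate; 14 benzyloxyacetaldehyde (3 equiv)
Product: 18 top-unit lactol on the dimer gallate, via enamine 15 (not isolated), via ortho-quinone methide 16 (not isolated), via hydroxy aldehyde 17 (not isolated)
Conditions: (S)-2-[diphenyl(trimethylsilyloxy)methyl]pyrrolidine (20 mol %), PhCO2H (20 mol %), CH2Cl2, 0 °C to rt
Reagents that add atoms: none
Why: Benzoic acid assists loss of water from 13 to give ortho-quinone methide 16, which is stabilised by two 2,4,6-trioxygenated rings and therefore forms under conditions that spare the ester, the benzyl ethers and the interflavan bond, while the amine converts 14 into (E)-enamine 15; the enamine α-carbon (future C3) adds to the exocyclic methide carbon (future C4), ring A re-aromatises, and hydrolysis returns the catalyst and gives hydroxy aldehyde 17. The closest known reaction type is the diarylprolinol silyl ether-catalysed Michael addition/hemiacetalisation (formal [4+2] annulation) of aldehydes with ortho-quinone methides generated in situ from ortho-hydroxybenzhydrols, which gives trans-3,4-disubstituted chroman-2-ols. The pyran ring closes by 6-exo-trig addition of the phenol oxygen (O1) to the aldehyde carbon (C2), a reversible hemiacetalisation that leaves C2 as a mixture of anomers. C3 is controlled by the catalyst: the diphenyl(trimethylsilyloxy)methyl group of the (S)-pyrrolidine shields one face of the s-trans (E)-enamine, so that the methide is attacked by the open face and C3 becomes R. C4 is controlled by the relative orientation of the partners: with the enamine nitrogen lying over the methide oxygen (endo, hetero-Diels–Alder-like) and the methide in its E geometry, the middle-unit aryl ends trans to the benzyloxy group (4β). The step needs site selectivity, 1,4-regioselectivity and catalyst-controlled facial selectivity: 13 has a single free phenol so only one methide can form, the exocyclic carbon is its only electrophilic position, the carbinol configuration of 13 is erased on ionisation, and the stereocentres of the dimer are remote from the reacting carbon, which should leave the choice of face to the catalyst.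

Step 10
Reactants: 19 5-bromobenzene-1,2,3-triol
Product: 20 5-bromo-1,2,3-tris(benzyloxy)benzene
Conditions: BnBr, K2CO3, DMF, rt
Reagents that add atoms: benzyl bromide, BrCc1ccccc1
Why: Williamson etherification of the three phenols; the aryl bromide is inert.

Step 11
Reactants: 18 top-unit lactol on the dimer gallate; 20 5-bromo-1,2,3-tris(benzyloxy)benzene (4 equiv)
Product: 23 anti alcohol, via aryllithium 21 (not isolated), via aryltitanium triisopropoxide 22 (not isolated)
Conditions: 20, n-BuLi, THF, −78 °C; ClTi(OiPr)3, −78 to −30 °C; 18, −30 to 0 °C; aq. NH4Cl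
Reagents that add atoms: none
Why: Bromine–lithium exchange and transmetalation give an aryltitanium triisopropoxide, a non-basic and non-chelating aryl donor that adds to aldehydes but not to the gallate ester (chemoselective 1,2-addition of an organotitanium reagent); lactol 18 reacts through aldehyde 17, and Felkin–Anh/Cornforth approach past the C3 hydrogen, anti to the C3 benzyloxy group and away from the diarylmethyl group, should give the anti (2S,3R) alcohol.

Step 12
Reactants: 23 anti alcohol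
Product: 24 icosa-O-benzyl trimer
Conditions: PPh3, DIAD, toluene/THF, 0 °C to rt
Reagents that add atoms: none
Why: Intramolecular Mitsunobu etherification: the ring A phenol, the only acidic hydroxyl, displaces the activated benzylic oxygen in a 6-exo-tet SN2 closure with inversion (2S to 2R), which sets the 2,3-cis relation; the electron-withdrawing C3 benzyloxy group next to the benzylic carbon disfavours ionisation and hence loss of stereospecificity.

Step 13
Reactants: 24 icosa-O-benzyl trimer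
Product: 25 CNP0278699.1
Conditions: H2 (1 atm), Pd(OH)2/C, THF/MeOH/H2O, rt; filtration, lyophilisation
Reagents that add atoms: none
Why: Hydrogenolysis of all twenty benzyl ethers over Pd(OH)2 on carbon under neutral conditions, the established last step for O-benzylated proanthocyanidin gallates; the ester, the interflavan bonds and every stereocentre are untouched.

Compound list
1 | (−)-epigallocatechin, (2R,3R)-2-(3,4,5-trihydroxyphenyl)chromane-3,5,7-triol | Oc1cc(O)c2c(c1)O[C@H](c1cc(O)c(O)c(O)c1)[C@H](O)C2 | starting material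
2 | 5,7,3',4',5'-penta-O-benzyl-epigallocatechin, (2R,3R), 3-OH free | O[C@@H]1Cc2c(OCc9ccccc9)cc(OCc9ccccc9)cc2O[C@@H]1c1cc(OCc9ccccc9)c(OCc9ccccc9)c(OCc9ccccc9)c1 | intermediate
3 | 8-bromo-5,7,3',4',5'-penta-O-benzyl-epigallocatechin, (2R,3R) | O[C@@H]1Cc2c(OCc9ccccc9)cc(OCc9ccccc9)c(Br)c2O[C@@H]1c1cc(OCc9ccccc9)c(OCc9ccccc9)c(OCc9ccccc9)c1 | intermediate
4 | 8-bromo-4β-(2-ethoxyethoxy)-5,7,3',4',5'-penta-O-benzyl-epigallocatechin, 2,3-cis, C4 ether trans to 3-OH | O[C@@H]1[C@@H](OCCOCC)c2c(OCc9ccccc9)cc(OCc9ccccc9)c(Br)c2O[C@@H]1c1cc(OCc9ccccc9)c(OCc9ccccc9)c(OCc9ccccc9)c1 | intermediate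
5 | 3,5,7,3',4',5'-hexa-O-benzyl-epigallocatechin, (2R,3R) | c1c(OCc9ccccc9)cc(OCc9ccccc9)c2c1O[C@H](c1cc(OCc9ccccc9)c(OCc9ccccc9)c(OCc9ccccc9)c1)[C@H](OCc9ccccc9)C2 | intermediate
6 | 8-bromo dimer alcohol: 8-bromo-penta-O-benzyl-epigallocatechin-(4β→8)-hexa-O-benzyl-epigallocatechin, upper 3-OH free, interflavan bond trans to it | O[C@@H]1[C@@H](c2c(OCc9ccccc9)cc(OCc9ccccc9)c3c2O[C@H](c2cc(OCc9ccccc9)c(OCc9ccccc9)c(OCc9ccccc9)c2)[C@H](OCc9ccccc9)C3)c2c(OCc9ccccc9)cc(OCc9ccccc9)c(Br)c2O[C@@H]1c1cc(OCc9ccccc9)c(OCc9ccccc9)c(OCc9ccccc9)c1 | intermediate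
7 | dilithio species: lithium 3-alkoxide and C8 aryllithium of the dimer | [Li]O[C@@H]1[C@@H](c2c(OCc9ccccc9)cc(OCc9ccccc9)c3c2O[C@H](c2cc(OCc9ccccc9)c(OCc9ccccc9)c(OCc9ccccc9)c2)[C@H](OCc9ccccc9)C3)c2c(OCc9ccccc9)cc(OCc9ccccc9)c([Li])c2O[C@@H]1c1cc(OCc9ccccc9)c(OCc9ccccc9)c(OCc9ccccc9)c1 | intermediate
8 | 8-formyl dimer alcohol: as 6 with CHO in place of Br | O[C@@H]1[C@@H](c2c(OCc9ccccc9)cc(OCc9ccccc9)c3c2O[C@H](c2cc(OCc9ccccc9)c(OCc9ccccc9)c(OCc9ccccc9)c2)[C@H](OCc9ccccc9)C3)c2c(OCc9ccccc9)cc(OCc9ccccc9)c(C=O)c2O[C@@H]1c1cc(OCc9ccccc9)c(OCc9ccccc9)c(OCc9ccccc9)c1 | intermediate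
9 | 3,4,5-tris(benzyloxy)benzoic acid | OC(=O)c1cc(OCc9ccccc9)c(OCc9ccccc9)c(OCc9ccccc9)c1 | starting material
10 | 8-formyl dimer gallate: 3-O-[3,4,5-tris(benzyloxy)benzoyl] ester of 8 | O=C(O[C@@H]1[C@@H](c2c(OCc9ccccc9)cc(OCc9ccccc9)c3c2O[C@H](c2cc(OCc9ccccc9)c(OCc9ccccc9)c(OCc9ccccc9)c2)[C@H](OCc9ccccc9)C3)c2c(OCc9ccccc9)cc(OCc9ccccc9)c(C=O)c2O[C@@H]1c1cc(OCc9ccccc9)c(OCc9ccccc9)c(OCc9ccccc9)c1)c1cc(OCc9ccccc9)c(OCc9ccccc9)c(OCc9ccccc9)c1 | intermediate
11 | 3,5-bis(benzyloxy)phenol | Oc1cc(OCc9ccccc9)cc(OCc9ccccc9)c1 | starting material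
12 | bromomagnesium 3,5-bis(benzyloxy)phenoxide | Br[Mg]Oc1cc(OCc9ccccc9)cc(OCc9ccccc9)c1 | intermediate
13 | ortho-hydroxy diarylmethanol: dimer gallate bearing at C8 of the galloylated unit a CH(OH) group that carries a 2-hydroxy-4,6-bis(benzyloxy)phenyl ring; carbinol epimer mixture | O=C(O[C@@H]1[C@@H](c2c(OCc9ccccc9)cc(OCc9ccccc9)c3c2O[C@H](c2cc(OCc9ccccc9)c(OCc9ccccc9)c(OCc9ccccc9)c2)[C@H](OCc9ccccc9)C3)c2c(OCc9ccccc9)cc(OCc9ccccc9)c(C(O)c4c(OCc9ccccc9)cc(OCc9ccccc9)cc4O)c2O[C@@H]1c1cc(OCc9ccccc9)c(OCc9ccccc9)c(OCc9ccccc9)c1)c1cc(OCc9ccccc9)c(OCc9ccccc9)c(OCc9ccccc9)c1 | intermediate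
14 | benzyloxyacetaldehyde | O=CCOCc1ccccc1 | starting material
15 | (E)-enamine of 14 with (S)-2-[diphenyl(trimethylsilyloxy)methyl]pyrrolidine | C[Si](C)(C)OC(c1ccccc1)(c1ccccc1)[C@@H]1CCCN1/C=C/OCc1ccccc1 | intermediate
16 | ortho-quinone methide of top ring A, exocyclic carbon on C8 of the galloylated unit, E geometry (aryl anti to the ring carbonyl) | O=C(O[C@@H]1[C@@H](c2c(OCc9ccccc9)cc(OCc9ccccc9)c3c2O[C@H](c2cc(OCc9ccccc9)c(OCc9ccccc9)c(OCc9ccccc9)c2)[C@H](OCc9ccccc9)C3)c2c(OCc9ccccc9)cc(OCc9ccccc9)c(/C=C4\C(OCc9ccccc9)=CC(OCc9ccccc9)=CC4=O)c2O[C@@H]1c1cc(OCc9ccccc9)c(OCc9ccccc9)c(OCc9ccccc9)c1)c1cc(OCc9ccccc9)c(OCc9ccccc9)c(OCc9ccccc9)c1 | intermediate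
17 | hydroxy aldehyde: open form of 18, (3R)-2-benzyloxy aldehyde with free ring A phenol | O=C(O[C@@H]1[C@@H](c2c(OCc9ccccc9)cc(OCc9ccccc9)c3c2O[C@H](c2cc(OCc9ccccc9)c(OCc9ccccc9)c(OCc9ccccc9)c2)[C@H](OCc9ccccc9)C3)c2c(OCc9ccccc9)cc(OCc9ccccc9)c([C@@H](c4c(OCc9ccccc9)cc(OCc9ccccc9)cc4O)[C@@H](OCc9ccccc9)C=O)c2O[C@@H]1c1cc(OCc9ccccc9)c(OCc9ccccc9)c(OCc9ccccc9)c1)c1cc(OCc9ccccc9)c(OCc9ccccc9)c(OCc9ccccc9)c1 | intermediate
18 | top-unit lactol: 3-benzyloxy-5,7-bis(benzyloxy)chroman-2-ol joined through C4 to C8 of the galloylated dimer; 3R, C4 aryl trans to 3-OBn (4β), C2 mixed | O=C(O[C@@H]1[C@@H](c2c(OCc9ccccc9)cc(OCc9ccccc9)c3c2O[C@H](c2cc(OCc9ccccc9)c(OCc9ccccc9)c(OCc9ccccc9)c2)[C@H](OCc9ccccc9)C3)c2c(OCc9ccccc9)cc(OCc9ccccc9)c([C@H]3c4c(OCc9ccccc9)cc(OCc9ccccc9)cc4OC(O)[C@@H]3OCc9ccccc9)c2O[C@@H]1c1cc(OCc9ccccc9)c(OCc9ccccc9)c(OCc9ccccc9)c1)c1cc(OCc9ccccc9)c(OCc9ccccc9)c(OCc9ccccc9)c1 | intermediate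
19 | 5-bromobenzene-1,2,3-triol | Oc1cc(Br)cc(O)c1O | starting material
20 | 5-bromo-1,2,3-tris(benzyloxy)benzene | Brc1cc(OCc9ccccc9)c(OCc9ccccc9)c(OCc9ccccc9)c1 | intermediate
21 | 3,4,5-tris(benzyloxy)phenyllithium | [Li]c1cc(OCc9ccccc9)c(OCc9ccccc9)c(OCc9ccccc9)c1 | intermediate
22 | [3,4,5-tris(benzyloxy)phenyl]titanium triisopropoxide | CC(C)O[Ti](OC(C)C)(OC(C)C)c1cc(OCc9ccccc9)c(OCc9ccccc9)c(OCc9ccccc9)c1 | intermediate
23 | anti alcohol: ring-opened top unit with free ring A phenol, (2S)-carbinol bearing the 3,4,5-tris(benzyloxy)phenyl ring, anti to the (3R)-benzyloxy group | O=C(O[C@@H]1[C@@H](c2c(OCc9ccccc9)cc(OCc9ccccc9)c3c2O[C@H](c2cc(OCc9ccccc9)c(OCc9ccccc9)c(OCc9ccccc9)c2)[C@H](OCc9ccccc9)C3)c2c(OCc9ccccc9)cc(OCc9ccccc9)c([C@@H](c4c(OCc9ccccc9)cc(OCc9ccccc9)cc4O)[C@@H](OCc9ccccc9)[C@@H](O)c4cc(OCc9ccccc9)c(OCc9ccccc9)c(OCc9ccccc9)c4)c2O[C@@H]1c1cc(OCc9ccccc9)c(OCc9ccccc9)c(OCc9ccccc9)c1)c1cc(OCc9ccccc9)c(OCc9ccccc9)c(OCc9ccccc9)c1 | intermediate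
24 | icosa-O-benzyl trimer: the target with all twenty free hydroxyls as benzyl ethers; top unit 2R,3R, 4β | O=C(O[C@@H]1[C@@H](c2c(OCc9ccccc9)cc(OCc9ccccc9)c3c2O[C@H](c2cc(OCc9ccccc9)c(OCc9ccccc9)c(OCc9ccccc9)c2)[C@H](OCc9ccccc9)C3)c2c(OCc9ccccc9)cc(OCc9ccccc9)c([C@H]3c4c(OCc9ccccc9)cc(OCc9ccccc9)cc4O[C@H](c4cc(OCc9ccccc9)c(OCc9ccccc9)c(OCc9ccccc9)c4)[C@@H]3OCc9ccccc9)c2O[C@@H]1c1cc(OCc9ccccc9)c(OCc9ccccc9)c(OCc9ccccc9)c1)c1cc(OCc9ccccc9)c(OCc9ccccc9)c(OCc9ccccc9)c1 | intermediate
25 | CNP0278699.1, epigallocatechin-(4β→8)-epigallocatechin 3-O-gallate-(4β→8)-epigallocatechin | O=C(O[C@@H]1[C@@H](c2c(O)cc(O)c3c2O[C@H](c2cc(O)c(O)c(O)c2)[C@H](O)C3)c2c(O)cc(O)c([C@H]3c4c(O)cc(O)cc4O[C@H](c4cc(O)c(O)c(O)c4)[C@@H]3O)c2O[C@@H]1c1cc(O)c(O)c(O)c1)c1cc(O)c(O)c(O)c1 | target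

Total step count: 13. Longest linear sequence: 11 steps (1, 2, 3, 5, 6, 7, 8, 9, 11, 12, 13).

Steps most likely to fail

Step 9. The hindered methide may react with the enamine more slowly than 14 condenses with itself or than the methide oligomerises. Facial selectivity at C4 may also be poor, because the methide can equilibrate between its two geometries; the 5-benzyloxy group crowds the E form. The fallback replaces the de novo construction by a third flavan coupling and sets out from 6. The dilithio species 7 is quenched with methanol in place of DMF to give the debrominated dimer alcohol F1. Esterification with 9 (DCC, DMAP) gives the debrominated dimer gallate F2. Separately, 5 is oxidised with DDQ and 2-ethoxyethanol to 4β-(2-ethoxyethoxy)-hexa-O-benzyl-epigallocatechin F3. Coupling of F3 with an excess of F2 (Me3SiOTf, CH2Cl2, −78 °C) should take place at C8 of the galloylated unit, anti to the C3 benzyloxy group, and gives 24, where the route is rejoined.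

Step 11. Ring opening of the titanium-bound lactol may be slow, and aryl delivery may be steered by the titanium phenoxide, which would erode or reverse the anti selectivity. The fallback sets the carbinol centre with hydride instead of with the aryl group and sets out from 18. The same aryl addition, run without regard to selectivity, gives 23 together with its C2 epimer, the syn alcohol F4. The mixture is oxidised (Dess–Martin periodinane, NaHCO3, CH2Cl2) to the aryl ketone F5. Chelation-controlled reduction with Zn(BH4)2 (Et2O, −20 °C), with zinc held between the ketone and the C3 benzyloxy oxygen and hydride arriving past the C3 hydrogen, gives the anti alcohol 23, where the route is rejoined.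

Step 8. The hindered, electron-rich aldehyde may add the phenoxide too slowly, or the magnesium salt of the product may ionise and take up a second phenoxide (over-arylation to a triarylmethane). The fallback uses a preformed aryl nucleophile and sets out from 11. ortho-Bromination (NBS, cat. i-Pr2NH, CH2Cl2) gives 2-bromo-3,5-bis(benzyloxy)phenol F6, and allylation (allyl bromide, K2CO3, DMF) gives the allyl ether F7. Bromine–lithium exchange (n-BuLi, THF, −78 °C) gives the aryllithium F8, which is added at −78 °C to aldehyde 10 to give the O-allyl diarylmethanol F9. Deallylation with Pd(PPh3)4 and morpholine (THF, rt) gives 13, where the route is rejoined.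

Further compounds
F1 | step 9 | debrominated dimer alcohol: penta-O-benzyl-epigallocatechin-(4β→8)-hexa-O-benzyl-epigallocatechin, upper 3-OH free | O[C@@H]1[C@@H](c2c(OCc9ccccc9)cc(OCc9ccccc9)c3c2O[C@H](c2cc(OCc9ccccc9)c(OCc9ccccc9)c(OCc9ccccc9)c2)[C@H](OCc9ccccc9)C3)c2c(OCc9ccccc9)cc(OCc9ccccc9)cc2O[C@@H]1c1cc(OCc9ccccc9)c(OCc9ccccc9)c(OCc9ccccc9)c1
F2 | step 9 | debrominated dimer gallate: 3-O-[3,4,5-tris(benzyloxy)benzoyl] ester of F1 | O=C(O[C@@H]1[C@@H](c2c(OCc9ccccc9)cc(OCc9ccccc9)c3c2O[C@H](c2cc(OCc9ccccc9)c(OCc9ccccc9)c(OCc9ccccc9)c2)[C@H](OCc9ccccc9)C3)c2c(OCc9ccccc9)cc(OCc9ccccc9)cc2O[C@@H]1c1cc(OCc9ccccc9)c(OCc9ccccc9)c(OCc9ccccc9)c1)c1cc(OCc9ccccc9)c(OCc9ccccc9)c(OCc9ccccc9)c1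
F3 | step 9 | 4β-(2-ethoxyethoxy)-3,5,7,3',4',5'-hexa-O-benzyl-epigallocatechin, C4 ether trans to 3-OBn | O(Cc9ccccc9)[C@@H]1[C@@H](OCCOCC)c2c(OCc9ccccc9)cc(OCc9ccccc9)cc2O[C@@H]1c1cc(OCc9ccccc9)c(OCc9ccccc9)c(OCc9ccccc9)c1
F4 | step 11 | syn alcohol: C2 epimer of 23, (2R)-carbinol syn to the (3R)-benzyloxy group | O=C(O[C@@H]1[C@@H](c2c(OCc9ccccc9)cc(OCc9ccccc9)c3c2O[C@H](c2cc(OCc9ccccc9)c(OCc9ccccc9)c(OCc9ccccc9)c2)[C@H](OCc9ccccc9)C3)c2c(OCc9ccccc9)cc(OCc9ccccc9)c([C@@H](c4c(OCc9ccccc9)cc(OCc9ccccc9)cc4O)[C@@H](OCc9ccccc9)[C@H](O)c4cc(OCc9ccccc9)c(OCc9ccccc9)c(OCc9ccccc9)c4)c2O[C@@H]1c1cc(OCc9ccccc9)c(OCc9ccccc9)c(OCc9ccccc9)c1)c1cc(OCc9ccccc9)c(OCc9ccccc9)c(OCc9ccccc9)c1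
F5 | step 11 | aryl ketone: 23 with the carbinol oxidised to C=O | O=C(O[C@@H]1[C@@H](c2c(OCc9ccccc9)cc(OCc9ccccc9)c3c2O[C@H](c2cc(OCc9ccccc9)c(OCc9ccccc9)c(OCc9ccccc9)c2)[C@H](OCc9ccccc9)C3)c2c(OCc9ccccc9)cc(OCc9ccccc9)c([C@@H](c4c(OCc9ccccc9)cc(OCc9ccccc9)cc4O)[C@@H](OCc9ccccc9)C(=O)c4cc(OCc9ccccc9)c(OCc9ccccc9)c(OCc9ccccc9)c4)c2O[C@@H]1c1cc(OCc9ccccc9)c(OCc9ccccc9)c(OCc9ccccc9)c1)c1cc(OCc9ccccc9)c(OCc9ccccc9)c(OCc9ccccc9)c1
F6 | step 8 | 2-bromo-3,5-bis(benzyloxy)phenol | Oc1cc(OCc9ccccc9)cc(OCc9ccccc9)c1Br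
F7 | step 8 | 1-(allyloxy)-2-bromo-3,5-bis(benzyloxy)benzene | C=CCOc1cc(OCc9ccccc9)cc(OCc9ccccc9)c1Br
F8 | step 8 | 2-(allyloxy)-4,6-bis(benzyloxy)phenyllithium | C=CCOc1cc(OCc9ccccc9)cc(OCc9ccccc9)c1[Li]
F9 | step 8 | O-allyl diarylmethanol: 13 with the free phenol as its allyl ether | O=C(O[C@@H]1[C@@H](c2c(OCc9ccccc9)cc(OCc9ccccc9)c3c2O[C@H](c2cc(OCc9ccccc9)c(OCc9ccccc9)c(OCc9ccccc9)c2)[C@H](OCc9ccccc9)C3)c2c(OCc9ccccc9)cc(OCc9ccccc9)c(C(O)c4c(OCc9ccccc9)cc(OCc9ccccc9)cc4OCC=C)c2O[C@@H]1c1cc(OCc9ccccc9)c(OCc9ccccc9)c(OCc9ccccc9)c1)c1cc(OCc9ccccc9)c(OCc9ccccc9)c(OCc9ccccc9)c1
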